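**Plan**

- The target is a 6-prenyl-5,7,2',4'-tetrahydroxyflavone with a (2S,3R)-2,3-dihydroxy-3,7-dimethyloct-6-enyl chain on C3. The C2'' oxygen is linked to the ring C carbonyl carbon through three carbons (O–C2''–C1''–C3–C4), so C4 can be carried as the carbonyl of a five-membered lactone on that oxygen until ring A is attached to it.
- Cuts, last to first: C4–C4a (ring C), the O1–C2 aryl vinyl ether bond, C3–C1'' (made together with the lactone), and the ring A C6–prenyl bond.
- Forward: epoxide 6 (from geraniol) and ring B keto ester 9 give aroyl lactone 11. Its Z-enol triflate 12 takes up ring A iodophenol 20 to give 21. Iodine–magnesium exchange then closes ring C while the lactone opens, and one acid step frees all hydroxyls.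
- Stereochemistry: both stereocentres come from one Sharpless epoxidation of geraniol followed by a Payne rearrangement/hydrolysis that inverts C2''. No C–O bond at either centre is broken afterwards. The Z geometry needed for ring closure comes from triflation of a lithium-chelated enolate.

Key step: step 14

Remark: hydroxy ester 10 and lactone 11 form as epimer mixtures at the carbon between the two carbonyl groups. That centre becomes planar in step 8 and is left undefined.

**Route**

Step 1
Reactants: 1 geraniol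
Product: 2 [(2R,3R)-3-methyl-3-(4-methylpent-3-en-1-yl)oxiran-2-yl]methanol
Conditions: Ti(OiPr)4 (5 mol%), D-(−)-diethyl tartrate (7 mol%), t-BuOOH, 4 Å MS, CH2Cl2, −20 °C
Reagents that add atoms: tert-butyl hydroperoxide, CC(C)(C)OO
Why: Sharpless asymmetric epoxidation, in which the titanium–D-tartrate complex binds the allylic alcohol and delivers oxygen to the face of the 2,3-alkene that gives the (2R,3R)-epoxide, while the unbound 6,7-alkene is left alone.

Step 2
Reactants: 2 [(2R,3R)-3-methyl-3-(4-methylpent-3-en-1-yl)oxiran-2-yl]methanol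
Product: 3 (2S,3R)-3,7-dimethyloct-6-ene-1,2,3-triol
Conditions: NaOH (0.5 M aq), t-BuOH, 75 °C
Reagents that add atoms: water, O
Why: Payne rearrangement followed by hydroxide opening of the terminal epoxide at C1 (direct hydroxide attack at C2 would give the same triol); C2 is inverted in the SN2 event and the C3–O bond is never broken, which sets the (2S,3R) configuration.

Step 3
Reactants: 3 (2S,3R)-3,7-dimethyloct-6-ene-1,2,3-triol
Product: 5 (2R)-6-methyl-2-[(2S)-oxiran-2-yl]hept-5-en-2-ol, via primary tosylate 4 (not isolated)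
Conditions: TsCl, Et3N, Bu2SnO (2 mol%), CH2Cl2, 0 °C; then K2CO3, MeOH, 0 °C
Reagents that add atoms: none
Why: Tin-acetal-catalysed sulfonylation of the primary hydroxyl of the 1,2-diol and Williamson-type 3-exo-tet closure by the secondary oxygen; only the C1–O bond is broken, so C2 keeps its configuration, and the weak base avoids Payne back-rearrangement.

Step 4
Reactants: 5 (2R)-6-methyl-2-[(2S)-oxiran-2-yl]hept-5-en-2-ol
Product: 6 triethyl({(2R)-6-methyl-2-[(2S)-oxiran-2-yl]hept-5-en-2-yl}oxy)silane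
Conditions: Et3SiOTf, 2,6-lutidine, CH2Cl2, −78 °C
Reagents that add atoms: triethylsilyl trifluoromethanesulfonate, CC[Si](CC)(CC)OS(=O)(=O)C(F)(F)F
Why: Silylation of a hindered tertiary alcohol with a silyl triflate and a hindered pyridine base, run cold so that the epoxide is not opened.

Step 5
Reactants: 7 methyl 2,4-dihydroxybenzoate
Product: 8 methyl 2,4-bis(methoxymethoxy)benzoate
Conditions: NaH, MOMCl, DMF, 0 → 23 °C
Reagents that add atoms: chloromethyl methyl ether, COCCl
Why: Williamson etherification of both phenoxides; NaH is used because the 2-hydroxyl is hydrogen-bonded to the ester.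

Step 6
Reactants: 8 methyl 2,4-bis(methoxymethoxy)benzoate
Product: 9 methyl 3-[2,4-bis(methoxymethoxy)phenyl]-3-oxopropanoate
Conditions: MeOAc, LiN(SiMe3)2 (2.5 equiv), THF, −78 → 0 °C; then AcOH
Reagents that add atoms: methyl acetate, CC(=O)OC
Why: Crossed Claisen condensation of the lithium enolate of methyl acetate with a non-enolisable aryl ester, driven forward by deprotonation of the keto ester formed.

Step 7
Reactants: 6 triethyl({(2R)-6-methyl-2-[(2S)-oxiran-2-yl]hept-5-en-2-yl}oxy)silane; 9 methyl 3-[2,4-bis(methoxymethoxy)phenyl]-3-oxopropanoate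
Product: 11 (5S)-3-[2,4-bis(methoxymethoxy)benzoyl]-5-[(2R)-6-methyl-2-(triethylsilyloxy)hept-5-en-2-yl]oxolan-2-one, via hydroxy keto ester 10 (not isolated)
Conditions: NaOMe, MeOH, 55 °C; then AcOH
Reagents that add atoms: none
Why: Alkylation of a β-keto ester enolate by SN2 opening of the monosubstituted epoxide at its CH2 terminus, then 5-exo-trig lactonisation of the secondary hydroxyl onto the methyl ester; neither C–O bond at the two stereocentres is broken, and the product is held as its enolate, which protects it from retro-Claisen cleavage.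

Step 8
Reactants: 11 (5S)-3-[2,4-bis(methoxymethoxy)benzoyl]-5-[(2R)-6-methyl-2-(triethylsilyloxy)hept-5-en-2-yl]oxolan-2-one
Product: 12 (Z)-[2,4-bis(methoxymethoxy)phenyl]{(5S)-5-[(2R)-6-methyl-2-(triethylsilyloxy)hept-5-en-2-yl]-2-oxooxolan-3-ylidene}methyl trifluoromethanesulfonate
Conditions: LiN(SiMe3)2, Et2O, −78 °C; Tf2O, −78 → −20 °C
Reagents that add atoms: trifluoromethanesulfonic anhydride, O=S(=O)(OS(=O)(=O)C(F)(F)F)C(F)(F)F
Why: O-sulfonylation of a β-dicarbonyl enolate; lithium bridges the enolate oxygen and the lactone carbonyl in ether, so the triflate ends up cis to the lactone carbonyl (Z).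

Step 9
Reactants: 13 phloroglucinol
Product: 14 3,5-bis(methoxymethoxy)phenol
Conditions: MOMCl (2 equiv), iPr2NEt, CH2Cl2/DMF, 0 °C
Reagents that add atoms: chloromethyl methyl ether, COCCl
Why: Statistical Williamson etherification of a symmetric triphenol; the bis-ether is separated from mono- and tris-ethers by chromatography.

Step 10
Reactants: 14 3,5-bis(methoxymethoxy)phenol
Product: 15 [3,5-bis(methoxymethoxy)phenoxy]tri(propan-2-yl)silane
Conditions: iPr3SiCl, imidazole, DMF, 23 °C
Reagents that add atoms: chlorotri(propan-2-yl)silane, CC(C)[Si](Cl)(C(C)C)C(C)C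
Why: Standard silylation of a phenol; the bulky silyl ether masks the acidic proton and does not direct lithiation.

Step 11
Reactants: 15 [3,5-bis(methoxymethoxy)phenoxy]tri(propan-2-yl)silane; 16 1-bromo-3-methylbut-2-ene
Product: 19 3,5-bis(methoxymethoxy)-4-(3-methylbut-2-en-1-yl)phenol, via aryllithium 17 (not isolated), via prenylated silyl ether 18 (not isolated)
Conditions: n-BuLi, THF, 0 °C; CuBr·SMe2 (10 mol%), 16, −78 → 0 °C; then Bu4NF, 23 °C; AcOH
Reagents that add atoms: none
Why: Directed ortho-metalation at the carbon flanked by the two MOM ethers, copper-catalysed allylation at the primary carbon of prenyl bromide, and fluoride cleavage of the aryl silyl ether in the same flask.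

Step 12
Reactants: 19 3,5-bis(methoxymethoxy)-4-(3-methylbut-2-en-1-yl)phenol
Product: 20 2-iodo-3,5-bis(methoxymethoxy)-4-(3-methylbut-2-en-1-yl)phenol
Conditions: N-iodosuccinimide (1.0 equiv), CH2Cl2, −40 → 0 °C
Reagents that add atoms: N-iodosuccinimide, O=C1CCC(=O)N1I
Why: Electrophilic aromatic iodination ortho to the free phenol; the two ortho carbons are equivalent by symmetry and the trioxygenated ring reacts faster than the prenyl alkene.

Step 13
Reactants: 12 (Z)-[2,4-bis(methoxymethoxy)phenyl]{(5S)-5-[(2R)-6-methyl-2-(triethylsilyloxy)hept-5-en-2-yl]-2-oxooxolan-3-ylidene}methyl trifluoromethanesulfonate; 20 2-iodo-3,5-bis(methoxymethoxy)-4-(3-methylbut-2-en-1-yl)phenol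
Product: 21 (3Z,5S)-3-{[2,4-bis(methoxymethoxy)phenyl][2-iodo-3,5-bis(methoxymethoxy)-4-(3-methylbut-2-en-1-yl)phenoxy]methylidene}-5-[(2R)-6-methyl-2-(triethylsilyloxy)hept-5-en-2-yl]oxolan-2-one
Conditions: Cs2CO3, DABCO (20 mol%), MeCN, 0 → 23 °C
Reagents that add atoms: none
Why: Nucleophilic vinylic substitution (conjugate addition–elimination) of the caesium phenoxide at the β-carbon of the β-sulfonyloxy alkylidene lactone; triflate leaves from the transient enolate before C–C rotation, so the Z geometry is kept, and DABCO steers attack to carbon instead of sulfonyl sulfur.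

Step 14
Reactants: 21 (3Z,5S)-3-{[2,4-bis(methoxymethoxy)phenyl][2-iodo-3,5-bis(methoxymethoxy)-4-(3-methylbut-2-en-1-yl)phenoxy]methylidene}-5-[(2R)-6-methyl-2-(triethylsilyloxy)hept-5-en-2-yl]oxolan-2-one
Product: 23 2-[2,4-bis(methoxymethoxy)phenyl]-3-[(2S,3R)-2-hydroxy-3,7-dimethyl-3-(triethylsilyloxy)oct-6-en-1-yl]-5,7-bis(methoxymethoxy)-6-(3-methylbut-2-en-1-yl)-4H-chromen-4-one, via arylmagnesium chloride 22 (not isolated)
Conditions: iPrMgCl·LiCl (1.2 equiv), THF, −40 → 0 °C; aq NH4Cl
Reagents that add atoms: none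
Why: Proposed new method: iodine–magnesium exchange at the ring A iodide, helped by the two flanking oxygen substituents, should outpace addition of iPrMgCl to the deactivated vinylogous-carbonate lactone at −40 °C, and arylmagnesium 22 then attacks the lactone carbonyl to form the C4–C4a bond; the tetrahedral magnesium alkoxide collapses by expelling the C2'' alkoxide, which opens the lactone and leaves a chromone carbonyl that is too deactivated for a second addition. The closest known reaction type is the Parham cycloacylation, in which an aryl–metal made by halogen–metal exchange is acylated intramolecularly by an ester, amide or lactone; its use on an α-(aryloxymethylidene) lactone to give a chromone has no direct precedent. Ring C closes in a 6-exo-trig mode, the carbonyl oxygen lying outside the new six-membered ring. No stereocentre is formed, and C2'' and C3'' are untouched because the acyl C–O bond breaks while the C2''–O bond stays. The step needs exchange before carbonyl or conjugate addition, which the iodide, the LiCl-activated reagent and the low temperature secure, and it needs the Z geometry set in steps 8 and 13, which holds the metalated carbon next to the carbonyl; the iodine marks the only carbon that can become C4a, so only the 6-prenyl isomer can form.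

Step 15
Reactants: 23 2-[2,4-bis(methoxymethoxy)phenyl]-3-[(2S,3R)-2-hydroxy-3,7-dimethyl-3-(triethylsilyloxy)oct-6-en-1-yl]-5,7-bis(methoxymethoxy)-6-(3-methylbut-2-en-1-yl)-4H-chromen-4-one
Product: 24 2-(2,4-dihydroxyphenyl)-3-[(2S,3R)-2,3-dihydroxy-3,7-dimethyloct-6-en-1-yl]-5,7-dihydroxy-6-(3-methylbut-2-en-1-yl)-4H-chromen-4-one
Conditions: HCl (1.25 M in MeOH), 35 °C
Reagents that add atoms: none
Why: Acid-catalysed acetal exchange of the four aryl MOM ethers with methanol and solvolysis of the tertiary silyl ether in one operation; only O–CH2 and O–Si bonds break, so both stereocentres are retained, and the dilute acid and low temperature are chosen to spare the prenyl and chain alkenes.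

**Compound list**

1 | geraniol, (2E)-3,7-dimethylocta-2,6-dien-1-ol | CC(C)=CCC/C(C)=C/CO | starting material
2 | [(2R,3R)-3-methyl-3-(4-methylpent-3-en-1-yl)oxiran-2-yl]methanol | CC(C)=CCC[C@@]1(C)O[C@@H]1CO | intermediate
3 | (2S,3R)-3,7-dimethyloct-6-ene-1,2,3-triol | CC(C)=CCC[C@@](C)(O)[C@@H](O)CO | intermediate
4 | (2S,3R)-2,3-dihydroxy-3,7-dimethyloct-6-en-1-yl 4-methylbenzenesulfonate | CC(C)=CCC[C@@](C)(O)[C@@H](O)COS(=O)(=O)c1ccc(C)cc1 | intermediate (not isolated)
5 | (2R)-6-methyl-2-[(2S)-oxiran-2-yl]hept-5-en-2-ol | CC(C)=CCC[C@@](C)(O)[C@@H]1CO1 | intermediate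
6 | triethyl({(2R)-6-methyl-2-[(2S)-oxiran-2-yl]hept-5-en-2-yl}oxy)silane | CC(C)=CCC[C@@](C)(O[Si](CC)(CC)CC)[C@@H]1CO1 | intermediate
7 | methyl 2,4-dihydroxybenzoate | COC(=O)c1ccc(O)cc1O | starting material
8 | methyl 2,4-bis(methoxymethoxy)benzoate | COC(=O)c1ccc(OCOC)cc1OCOC | intermediate
9 | methyl 3-[2,4-bis(methoxymethoxy)phenyl]-3-oxopropanoate | COC(=O)CC(=O)c1ccc(OCOC)cc1OCOC | intermediate
10 | methyl (4S,5R)-2-[2,4-bis(methoxymethoxy)benzoyl]-4-hydroxy-5,9-dimethyl-5-(triethylsilyloxy)dec-8-enoate, C2 epimers | CC(C)=CCC[C@@](C)(O[Si](CC)(CC)CC)[C@@H](O)CC(C(=O)OC)C(=O)c1ccc(OCOC)cc1OCOC | intermediate (not isolated)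
11 | (5S)-3-[2,4-bis(methoxymethoxy)benzoyl]-5-[(2R)-6-methyl-2-(triethylsilyloxy)hept-5-en-2-yl]oxolan-2-one, C3 epimers | CC(C)=CCC[C@@](C)(O[Si](CC)(CC)CC)[C@@H]1CC(C(=O)c2ccc(OCOC)cc2OCOC)C(=O)O1 | intermediate
12 | (Z)-[2,4-bis(methoxymethoxy)phenyl]{(5S)-5-[(2R)-6-methyl-2-(triethylsilyloxy)hept-5-en-2-yl]-2-oxooxolan-3-ylidene}methyl trifluoromethanesulfonate | CC(C)=CCC[C@@](C)(O[Si](CC)(CC)CC)[C@@H]1C/C(=C(/OS(=O)(=O)C(F)(F)F)c2ccc(OCOC)cc2OCOC)C(=O)O1 | intermediate
13 | phloroglucinol, benzene-1,3,5-triol | Oc1cc(O)cc(O)c1 | starting material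
14 | 3,5-bis(methoxymethoxy)phenol | COCOc1cc(O)cc(OCOC)c1 | intermediate
15 | [3,5-bis(methoxymethoxy)phenoxy]tri(propan-2-yl)silane | COCOc1cc(O[Si](C(C)C)(C(C)C)C(C)C)cc(OCOC)c1 | intermediate
16 | 1-bromo-3-methylbut-2-ene | CC(C)=CCBr | starting material
17 | {2,6-bis(methoxymethoxy)-4-[tri(propan-2-yl)silyloxy]phenyl}lithium | [Li]c1c(OCOC)cc(O[Si](C(C)C)(C(C)C)C(C)C)cc1OCOC | intermediate (not isolated)
18 | [3,5-bis(methoxymethoxy)-4-(3-methylbut-2-en-1-yl)phenoxy]tri(propan-2-yl)silane | COCOc1cc(O[Si](C(C)C)(C(C)C)C(C)C)cc(OCOC)c1CC=C(C)C | intermediate (not isolated)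
19 | 3,5-bis(methoxymethoxy)-4-(3-methylbut-2-en-1-yl)phenol | COCOc1cc(O)cc(OCOC)c1CC=C(C)C | intermediate
20 | 2-iodo-3,5-bis(methoxymethoxy)-4-(3-methylbut-2-en-1-yl)phenol | COCOc1cc(O)c(I)c(OCOC)c1CC=C(C)C | intermediate
21 | (3Z,5S)-3-{[2,4-bis(methoxymethoxy)phenyl][2-iodo-3,5-bis(methoxymethoxy)-4-(3-methylbut-2-en-1-yl)phenoxy]methylidene}-5-[(2R)-6-methyl-2-(triethylsilyloxy)hept-5-en-2-yl]oxolan-2-one | CC(C)=CCC[C@@](C)(O[Si](CC)(CC)CC)[C@@H]1C/C(=C(/Oc2c(I)c(OCOC)c(CC=C(C)C)c(OCOC)c2)c2ccc(OCOC)cc2OCOC)C(=O)O1 | intermediate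
22 | arylmagnesium chloride of 21 (MgCl in place of iodine) | CC(C)=CCC[C@@](C)(O[Si](CC)(CC)CC)[C@@H]1C/C(=C(/Oc2c([Mg]Cl)c(OCOC)c(CC=C(C)C)c(OCOC)c2)c2ccc(OCOC)cc2OCOC)C(=O)O1 | intermediate (not isolated)
23 | 2-[2,4-bis(methoxymethoxy)phenyl]-3-[(2S,3R)-2-hydroxy-3,7-dimethyl-3-(triethylsilyloxy)oct-6-en-1-yl]-5,7-bis(methoxymethoxy)-6-(3-methylbut-2-en-1-yl)-4H-chromen-4-one | CC(C)=CCC[C@@](C)(O[Si](CC)(CC)CC)[C@@H](O)Cc1c(-c2ccc(OCOC)cc2OCOC)oc2cc(OCOC)c(CC=C(C)C)c(OCOC)c2c1=O | intermediate
24 | 2-(2,4-dihydroxyphenyl)-3-[(2S,3R)-2,3-dihydroxy-3,7-dimethyloct-6-en-1-yl]-5,7-dihydroxy-6-(3-methylbut-2-en-1-yl)-4H-chromen-4-one | CC(C)=CCC[C@@](C)(O)[C@@H](O)Cc1c(-c2ccc(O)cc2O)oc2cc(O)c(CC=C(C)C)c(O)c2c1=O | target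

**Step count and risks**

Total step count: 15. Longest linear sequence: 9 steps (1, 2, 3, 4, 7, 8, 13, 14, 15).

Steps most likely to fail:

1. Step 14. The alkylmagnesium may add to the lactone carbonyl or displace the aryloxy group before the exchange is complete, or the arylmagnesium may be protonated before it adds to the deactivated carbonyl. The fallback sets out from iodophenol 20 (with ester 8 and epoxide 6) and comes back at 23, building ring C by known chemistry and attaching the chain afterwards. Ester 8 is reduced (iBu2AlH, CH2Cl2, −78 °C) to 2,4-bis(methoxymethoxy)benzaldehyde F1, which is homologated with dimethyl (1-diazo-2-oxopropyl)phosphonate (K2CO3, MeOH) to 1-ethynyl-2,4-bis(methoxymethoxy)benzene F2. Carbonylative Sonogashira coupling–cyclisation of 20 with F2 (PdCl2(PPh3)2, CO 1 atm, Et2NH) gives 2-[2,4-bis(methoxymethoxy)phenyl]-5,7-bis(methoxymethoxy)-6-(3-methylbut-2-en-1-yl)-4H-chromen-4-one F3. Lithiation at C3 (LiN(iPr)2, THF, −78 °C) and iodine give 2-[2,4-bis(methoxymethoxy)phenyl]-3-iodo-5,7-bis(methoxymethoxy)-6-(3-methylbut-2-en-1-yl)-4H-chromen-4-one F4. Iodine–magnesium exchange on F4 (iPrMgCl·LiCl, −40 °C) and CuI-catalysed opening of epoxide 6 at its CH2 terminus then deliver 23.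

2. Step 13. The hindered phenoxide may attack the sulfonyl sulfur and transfer the triflyl group back to the enolate, or the alkene geometry may be lost during addition–elimination. The fallback sets out from enol triflate 12 and the iodine-free phenol 19 and comes back at 21. Palladium-catalysed C–O coupling (Pd2(dba)3, 2-(di-tert-butylphosphino)biphenyl, K3PO4, toluene, 80 °C), which retains the geometry, gives (3Z,5S)-3-{[2,4-bis(methoxymethoxy)phenyl][3,5-bis(methoxymethoxy)-4-(3-methylbut-2-en-1-yl)phenoxy]methylidene}-5-[(2R)-6-methyl-2-(triethylsilyloxy)hept-5-en-2-yl]oxolan-2-one F5. Iodination of F5 with N-iodosuccinimide (MeCN, −20 °C) at one of the two equivalent free carbons of the trioxygenated ring A then gives 21; competing iodination of ring B is the point to watch.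

3. Step 7. The stabilised enolate may open the hindered epoxide too slowly, so that silyl migration from the tertiary to the new secondary oxygen and retro-Claisen cleavage compete. The fallback sets out from epoxide 6 and comes back at 11, reversing the order of C–C bond formation. Sodium dimethyl malonate (NaOMe, MeOH, 60 °C) opens 6 and lactonises to methyl (5S)-5-[(2R)-6-methyl-2-(triethylsilyloxy)hept-5-en-2-yl]-2-oxooxolane-3-carboxylate F6. Krapcho demethoxycarbonylation (LiCl, wet DMSO, 130 °C) gives (5S)-5-[(2R)-6-methyl-2-(triethylsilyloxy)hept-5-en-2-yl]oxolan-2-one F7. Claisen acylation of the lithium enolate of F7 with ester 8 (LiN(SiMe3)2, 2.2 equiv, THF, −78 → 0 °C) gives 11.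

**Further compounds**

F1 | step 14 | 2,4-bis(methoxymethoxy)benzaldehyde | COCOc1ccc(C=O)c(OCOC)c1
F2 | step 14 | 1-ethynyl-2,4-bis(methoxymethoxy)benzene | COCOc1ccc(C#C)c(OCOC)c1
F3 | step 14 | 2-[2,4-bis(methoxymethoxy)phenyl]-5,7-bis(methoxymethoxy)-6-(3-methylbut-2-en-1-yl)-4H-chromen-4-one | COCOc1ccc(-c2cc(=O)c3c(OCOC)c(CC=C(C)C)c(OCOC)cc3o2)c(OCOC)c1
F4 | step 14 | 2-[2,4-bis(methoxymethoxy)phenyl]-3-iodo-5,7-bis(methoxymethoxy)-6-(3-methylbut-2-en-1-yl)-4H-chromen-4-one | COCOc1ccc(-c2oc3cc(OCOC)c(CC=C(C)C)c(OCOC)c3c(=O)c2I)c(OCOC)c1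
F5 | step 13 | (3Z,5S)-3-{[2,4-bis(methoxymethoxy)phenyl][3,5-bis(methoxymethoxy)-4-(3-methylbut-2-en-1-yl)phenoxy]methylidene}-5-[(2R)-6-methyl-2-(triethylsilyloxy)hept-5-en-2-yl]oxolan-2-one | CC(C)=CCC[C@@](C)(O[Si](CC)(CC)CC)[C@@H]1C/C(=C(/Oc2cc(OCOC)c(CC=C(C)C)c(OCOC)c2)c2ccc(OCOC)cc2OCOC)C(=O)O1
F6 | step 7 | methyl (5S)-5-[(2R)-6-methyl-2-(triethylsilyloxy)hept-5-en-2-yl]-2-oxooxolane-3-carboxylate, C3 epimers | CC(C)=CCC[C@@](C)(O[Si](CC)(CC)CC)[C@@H]1CC(C(=O)OC)C(=O)O1
F7 | step 7 | (5S)-5-[(2R)-6-methyl-2-(triethylsilyloxy)hept-5-en-2-yl]oxolan-2-one | CC(C)=CCC[C@@](C)(O[Si](CC)(CC)CC)[C@@H]1CCC(=O)O1
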